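Readings and results are calculated for an exercise; noise was put on by code.

A one-step world holds no intermediate, yet the elm run keeps 47.9% of its charge as intermediate at 25.0 h. So we reckon two steps, in fractions of the starting material charged, and write the balance of partner, the limiting reagent.

| flask | starting material | partner | free catalyst | second catalyst | remark | time |
|---|---|---|---|---|---|---|
| elm | 0.30 M | 0.80 equiv | 0.15 mol% | 5 mol% | run made earlier |  |
| maple | 0.30 M | 0.80 equiv | 0.23 mol% | 5 mol% | run made earlier |  |
| flask | 0.30 M | 0.800 equiv | 0.31 mol% | 5 mol% |  | 25 h |

| run | time / h | intermediate / % | product / % | starting material / % |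
|---|---|---|---|---|
| elm | 2.00 | 8.5 | 0.2 | 90.8 |
| elm | 6.00 | 21.8 | 1.9 | 75.7 |
| elm | 12.0 | 35.1 | 7.1 | 57.6 |
| elm | 20.0 | 44.6 | 15.8 | 40.3 |
| elm | 25.0 | 47.9 | 20.8 | 32.6 |
| maple | 5.00 | 27.5 | 2.1 | 70.2 |
| maple | 10.0 | 42.9 | 7.9 | 49.3 |
| maple | 15.0 | 52.0 | 13.6 | 34.6 |
| maple | 20.0 | 55.8 | 19.6 | 24.8 |
| maple | 25.0 | 56.6 | 26.2 | 17.1 |

(standard deviation of a reading: 0.3 percentage points)

1. the largest share of what was charged as starting material, at 25 h belongs to (product / intermediate / starting material)
2. the largest share itself, whichever of these holds it, in percent of the starting material charged



1. Starting material decays pseudo-first-order. The decay constant of maple over elm reads 1.58, against a loading ratio of 1.53. So we scale maple's constant by loading, which gives the flask 0.0952 h⁻¹, a half-life of 7.28 h.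

2. Partner left is its charge minus product. The late readings of elm give 0.0384 h⁻¹ and those of maple 0.0386 h⁻¹. Their mean, 0.0385 h⁻¹, is the drain constant: product rate over intermediate times partner left, read at 5 mol% of second catalyst.

3. With partner as charged, intermediate's half-life by this drain is 22.5 h, longer than starting material's, so intermediate piles up.

4. Partner left falls exponentially with the drain constant times the exposure, the time integral of intermediate. Ignoring product, the exposure is 15.5 h. A straight rise of product to maple's end value takes off 3.27 h. We therefore commit to product 30.0%, starting material 9.25% and intermediate 60.8%, the largest share. At that share partner's half-life is 29.6 h, longer than the run.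

The forecast, seeing that the rate of product “levels off near 1.2–1.3 %/h”, names intermediate at 62%, a little above our share.

The flask gives intermediate at 61.2%.

    starting material + free catalyst → free catalyst + intermediate (k = 1.70 M⁻¹ min⁻¹)
    partner + second catalyst + intermediate → second catalyst + product (k = 0.140 M⁻² min⁻¹)

At 25.0 h the flask makes intermediate at 0.759 of the rate at which it uses it up, each step taken net, and the drain constant on the flask's end state gives 0.746. The neighbour flask with 0.12 mol% of free catalyst ends with starting material 39.9% and product 18.2%. From these the drain constant gives partner left at 78.1% of its charge, and that flask holds 77%.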